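By 0.833 d Wednesday's run has stopped moving: starting material sits within the scatter of zero and intermediate A stays flat, averaging 74.7% over the last readings.

| setting | Wednesday's | flask |
|---|---|---|
| starting material | 20 mM (in portions, 3) | 20 mM (in portions, 3) |
| coupling partner | 30 mM | 60.0 mM |
| remark | run made earlier; portions every 4.0 h | the portions of starting material follow each other after 4.0 h, the first at the start |
| time |  | 15 d |

Wednesday's run (percent of the starting material charged)

| time / d | starting material / % | intermediate A / % | target / % |
|---|---|---|---|
| 0.250 | 6.9 | 45.1 | 0 |
| 0.333 | 3.6 | 50.5 | 0.6 |
| 0.500 | 5.0 | 71.2 | 1.4 |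
| 0.833 | 1.0 | 74.6 | 1.6 |
| 1.25 | 0 | 74.3 | 0 |
| 2.08 | 0 | 74.5 | 1.2 |
| 3.00 | 0.8 | 75.5 | 0 |

(standard deviation of a reading: 1 percentage point)

- at 15 d, what has stopped the reaction, if anything has (it is still moving / forward and back rates have come level / all of the starting material has reacted / the coupling partner has run out first)
- conversion of starting material at 15 d
- amount of intermediate A at 15 d, in percent of the starting material charged

- the reaction counts as stopped when no species that holds the starting material changes by six tenths of a point or more over the second half of the time

I carry one quantity, the hidden ratio g: the part of the charge not standing as intermediate A, divided by the part that does.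

g = (whole charge − plateau)/plateau = 0.338

Wednesday's run gives one g, and two extremes bracket the new flask. In the first, g is a loss of starting material competing with coupling, the inverse of a selectivity factor, so g scales as 1/[coupling partner]:

g = 0.169, intermediate A = 85.5%

In the second, g is intermediate A held in an unseen store by leftover partner, each unit of the store binding one partner beyond the one already in intermediate A, so g scales as [coupling partner] left. With Wednesday's split of the charge, that is 4.94 mM on Wednesday and 34.9 mM in the flask:

g = 2.39, intermediate A = 29.5%

The two pull opposite ways, and one g cannot show the split. I take equal parts, g = 1.28, and commit to intermediate A near 43.9%. Starting material read 0% at 1.25 d, far shorter than 15 d, so I expect it to be consumed.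

The forecast says all of the starting material has reacted, conversion 100% (99.5% to 100%) and intermediate A 85% (76% to 90%), on the grounds of “a side reaction second order in starting material, competing with coupling first order in partner”.

The flask gives all of the starting material has reacted, conversion 100% and intermediate A 74.3%: 11 percentage points below the forecast, and g = 0.346, close to Wednesday's.

    starting material + coupling partner → intermediate A (k = 0.00730 M⁻¹ s⁻¹)
    starting material + coupling partner → intermediate B (k = 1.60 × 10⁻⁴ M⁻¹ s⁻¹)
    intermediate B → side product B (k = 3.70 × 10⁻⁴ s⁻¹)
    starting material → side product A (k = 3.40 × 10⁻⁵ s⁻¹)
    intermediate B → target (k = 3.60 × 10⁻⁵ s⁻¹)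
    coupling partner + intermediate A ⇌ intermediate C (K = 5.30 M⁻¹, k = 3.70 × 10⁻⁴ M⁻¹ s⁻¹)

In the flask, coupling into intermediate A ran while starting material was present, with a half-life by this step of 0.53 h at 0.186 d, and side product A reached 8.50%. Meanwhile partner carried intermediate A into intermediate C, which held 9.32% at 0.333 d and 15.2% at 7.50 d. In the neighbour flask with 240 mM of coupling partner, g is 1.20, with intermediate C at 50.6% against intermediate A at 45.4%.

The earlier runs and the new flask stem from a simulated flask with made-up constants; scatter was added.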